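- At early times the protic impurity takes free monomer first: its half-life by quenching alone, with free monomer as charged, 0.42 s, is far shorter than the 20 s of free monomer in the uncatalysed step alone. So both flasks effectively start from M₀ = 0.0475 M of free monomer, and the impurity touches no chain.

in all of them: free monomer 0.050 M; protic impurity 2.50 mM; initiator 0.25 mM
- violet: time 30 s
- grey: time 100 s

    free monomer → uncatalysed product (k1 = 0.034 s⁻¹)
    free monomer + initiator → living end + monomer in chains (k2 = 4.2 L mol⁻¹ s⁻¹)
    free monomer + living end → monomer in chains + living end, rate k3*[living end]*[free monomer] (k3 = 52 L mol⁻¹ s⁻¹)
    protic impurity + free monomer → quenched substrate (k4 = 33 L mol⁻¹ s⁻¹)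

- which of the two ends with the longer chains by the average number of monomer units in a chain (chains begun, living or dead) ("neither" if they lie within 10 %) (violet / grey / neither)
- average number of monomer units in a chain (chains begun, living or dead) at the end, violet
- average number of monomer units in a chain (chains begun, living or dead) at the end, grey

- the average divides the monomer in chains by the number of chains begun, living and dead together
- run time (violet): 30 s

- The zero of my scale is the statistical case: all chains begin together, and each holds one unit plus kp·E, where kp is the propagation constant and E is the exposure, the time integral of free monomer concentration.
- Real chains begin at random. With ki the initiation constant, initiator falls as exp(−ki·E), and the average chain loses the initiation lag w = 0.238 M·s, the exposure it waits before it begins. With f = one minus exp(−ki·E), the share of initiator begun, my average length is n = one + kp(E/f − w).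
- As a first pass, take living ends at the full initiator charge. Free monomer then decays pseudo-first-order at kd = 0.0470 s⁻¹, which gives a final exposure of M₀/kd = 1.01 M·s.
- The weak link is that the ends are not there at the start. I reforge it with a balance: M₀ goes to uncatalysed product and into chains, and solving that with n, taking f as one, gives a final exposure Ef = 1.07 M·s.
- Exposure at a given time is Ef minus the free monomer M still present over kd. To find M, I let the ends arrive late by d = 5.01 s, the mean wait of initiator at M₀.
- For violet, M = 0.0124 M, E = 0.808 M·s and n = 32.1.
- For grey, M = 4.61 × 10⁻⁴ M, E = 1.06 M·s and n = 44.5. I commit to grey, longer by 38.6 %, which is more than the margin of 10 %.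
- The forecast gives grey, with 32 for violet and 44.4 for grey, on the ground that “the average length then tracks the monomer exposure”.
- The simulation gives grey, with 31.9 for violet and 44.4 for grey.
- The neighbouring flask is grey with 6.3 × 10⁻⁵ M of initiator. The lag w stays 0.238 M·s, while kd becomes 0.0373 s⁻¹ and Ef becomes 1.29 M·s. At 100 s this leaves M = 0.00116 M, so E = 1.26 M·s and n = 54.6. The simulated neighbour ends at 54.6, with 6.84 % of the charged free monomer in chains.

The rate constants are assumed; the rest is arithmetic.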